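**Plan**

1. Retrosynthesis: the two tertiary ether bonds q4–O–C8 (ring A) and q4–O–C1 (ring B) are cut first, then in each pyridone the q3–q4 and N–q2 bonds. This leaves a tricyclic bis-δ-lactone and two molecules of N-methylisatoic anhydride.
2. Enabling feature: in each quinolone, q2(=O) and q3 together with the tertiary oxygen on C8 (ring A) or C1 (ring B) are the carbonyl, α-carbon and alkyl oxygen of a δ-lactone. Both heteroaryl rings can therefore be grown on CH2–C(=O)–O units at C3 and C5 instead of being coupled to these hindered methines.
3. The bis-lactone is cut at its two C–O bonds (alkene hydro-acyloxylation), at C3–CH2 (enolate alkylation beside a temporary C2 ketone) and at C5–CH2 (Johnson–Claisen shift), back to (S)-limonene.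
4. Forward order: the limonene ring is kept; C5 chain (step 3), C2 ketone and C3 chain (steps 4–5), ketone removed (steps 6–7), bridged lactone B and fused lactone A (step 8), both pyridone rings at once (step 9), pyran rings B and A (step 10).
5. Stereochemistry: C4 comes from (S)-limonene; C5 from the suprafacial [3,3] shift of a C1–O bond lying cis to isopropenyl; C3 from alkylation anti to isopropenyl; C1 from capture of the C1 cation by the axial C5 substituent (lactone B in step 8, ring B again in step 10).

Key step: step 9

Remark on labels: all intermediates carry the p-menthane labels of the target core: C1 (quaternary, CH3 and O), C2 and C6 (CH2), C3 (CH bearing fused quinolone A), C4 (CH bearing C8 = CMe2O), C5 (CH bearing bridged quinolone B); q2–q4 are quinolone ring positions. In these labels the ring alkene of limonene is C1=C6. The (S)-enantiomer of limonene is the one whose C4 matches the target when the chain cis to C8 is placed on C5.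

**Route**

Step 1
Reactants: 1 (S)-(−)-limonene
Product: 3 (1R,2S,4S)-limonene 1,2-oxide, via bromohydrin 2 (not isolated)
Conditions: NBS, acetone/H2O, 0 °C; then aq NaOH, 25 °C
Reagents that add atoms: water, O
Why: Bromohydrin formation followed by Williamson-type oxirane closure: the trisubstituted ring alkene reacts before the isopropenyl group, water opens the bromonium ion at tertiary C1 in the trans-diaxial (Fürst–Plattner) mode, which is open only to the bromonium ion anti to isopropenyl and places OH on C1 cis and Br on C6 trans to that group, and hydroxide then closes the oxirane with inversion at C6, so the new C1 and C6 centres carry oxygen cis to isopropenyl.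

Step 2
Reactants: 3 (1R,2S,4S)-limonene 1,2-oxide
Product: 6 (1R,4S)-p-mentha-2,8-dien-1-ol, via hydroxy selenide 4 (not isolated), via selenoxide 5 (not isolated)
Conditions: PhSeSePh, NaBH4, EtOH, 80 °C; then 30% H2O2, THF, 0 → 25 °C
Reagents that add atoms: none
Why: Selenide-mediated epoxide-to-allylic-alcohol transposition: PhSe− opens the oxirane at the secondary carbon C6 trans-diaxially, oxidation gives the selenoxide, and its syn-elimination can only run toward C5 because C1 has no hydrogen, so the C5=C6 alkene forms while the C1–O bond, cis to isopropenyl, is not touched.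

Step 3
Reactants: 6 (1R,4S)-p-mentha-2,8-dien-1-ol; 7 triethyl orthoacetate
Product: 10 ethyl 2-[3-methyl-6-(prop-1-en-2-yl)cyclohex-2-en-1-yl]acetate (chain cis to isopropenyl), via mixed orthoester 8 (not isolated), via ketene acetal 9 (not isolated)
Conditions: MeC(OEt)3 (excess), EtCO2H (cat.), 140 °C, EtOH distilled off
Reagents that add atoms: triethyl orthoacetate (7), CCOC(C)(OCC)OCC
Why: Johnson–Claisen rearrangement: acid-catalysed exchange gives the mixed orthoester and then the ketene acetal, whose [3,3] shift within the ring is necessarily suprafacial and so delivers CH2CO2Et to C5 on the face that carried the C1 oxygen (cis to isopropenyl), transferring the C1 configuration to the new C5 centre and moving the alkene to C1=C6.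

Step 4
Reactants: 10 ethyl 2-[3-methyl-6-(prop-1-en-2-yl)cyclohex-2-en-1-yl]acetate
Product: 11 ethyl 2-[3-methyl-4-oxo-6-(prop-1-en-2-yl)cyclohex-2-en-1-yl]acetate
Conditions: Rh2(caprolactamate)4 (1 mol %), t-BuOOH (70% aq), K2CO3, CH2Cl2, 25 °C
Reagents that add atoms: tert-butyl hydroperoxide, CC(C)(C)OO
Why: Radical-chain allylic oxidation with t-BuOOH under dirhodium catalysis, of the type that turns limonene-like cyclohexenes into carvone-like enones in the presence of an isopropenyl group: C2 is the only allylic CH2, the tertiary allylic C–H bonds at C5 and C4 are hindered and cannot end as ketones, the allyl radical is captured at C2 rather than at C6, which is flanked by the substituted C5, and the mixed peroxide collapses to the C2 ketone; no stereocentre is formed.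

Step 5
Reactants: 11 ethyl 2-[3-methyl-4-oxo-6-(prop-1-en-2-yl)cyclohex-2-en-1-yl]acetate; 12 ethyl bromoacetate
Product: 14 diethyl 2,2'-[5-methyl-6-oxo-2-(prop-1-en-2-yl)cyclohex-4-ene-1,3-diyl]diacetate, via lithium enolate 13 (not isolated)
Conditions: LiN(iPr)2 (1.05 equiv), THF, −78 °C; BrCH2CO2Et, DMPU, −78 → −30 °C
Reagents that add atoms: ethyl bromoacetate (12), CCOC(=O)CBr
Why: Kinetic α'-deprotonation of a carvone-type enone and SN2 alkylation of the cross-conjugated lithium enolate: the ketone CH2 at C3 is deprotonated faster than the ester CH2 or the γ-CH at C5, and ethyl bromoacetate approaches C3 anti to the adjacent isopropenyl group (and to the cis C5 chain on the same face), as in α'-alkylations of carvone, which sets C3 with its chain trans to isopropenyl, also the more stable arrangement.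

Step 6
Reactants: 14 diethyl 2,2'-[5-methyl-6-oxo-2-(prop-1-en-2-yl)cyclohex-4-ene-1,3-diyl]diacetate; 15 p-toluenesulfonyl hydrazide
Product: 16 tosylhydrazone of 14
Conditions: TsNHNH2, EtOH, AcOH (cat.), 60 °C
Reagents that add atoms: p-toluenesulfonyl hydrazide (15), Cc1ccc(cc1)S(=O)(=O)NN
Why: Acid-catalysed hydrazone condensation at the only ketone, which reacts in the 1,2-sense as carvone does; the ethyl esters are inert in ethanol and C3, the one centre that could epimerise through the ene-hydrazine, already holds the more stable trans arrangement.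

Step 7
Reactants: 16 tosylhydrazone of 14
Product: 19 diethyl 2,2'-[5-methyl-2-(prop-1-en-2-yl)cyclohex-4-ene-1,3-diyl]diacetate, via N-boryl tosylhydrazide 17 (not isolated), via allylic diazene 18 (not isolated)
Conditions: catecholborane, CHCl3, 0 °C; then NaOAc·3H2O, 65 °C
Reagents that add atoms: none
Why: Alkene-transposing reduction of an enone tosylhydrazone with catecholborane (Kabalka reduction): hydride adds to the C=N carbon, acetate-induced loss of sulfinate gives the allylic diazene, and its retro-ene loss of N2 places hydrogen on C6 and the alkene at C1=C2, so the C2 oxygen is removed under conditions that leave the esters, the isopropenyl group and C3, C4, C5 untouched.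

Step 8
Reactants: 19 diethyl 2,2'-[5-methyl-2-(prop-1-en-2-yl)cyclohex-4-ene-1,3-diyl]diacetate
Product: 22 tricyclic bis-δ-lactone of the p-menthane-1,8-diol core, via diacid 20 (not isolated), via lactone B acid 21 (not isolated)
Conditions: LiOH, THF/H2O, 40 °C; aq HCl, extraction; then CF3SO3H (10 mol %), CH2Cl2, 0 → 25 °C
Reagents that add atoms: lithium hydroxide, [Li+].[OH-]
Why: Ester saponification followed by Brønsted-acid Markovnikov lactonisation of an unsaturated acid: protonation gives the tertiary C1 and C8 cations, the C5 carboxymethyl group, axial when C8 is equatorial, reaches C1 only from its own face and so sets C1 with oxygen cis to the C5 chain (bridged lactone B), the equatorial C3 chain closes the trans-fused lactone A on C8, and reversible ionisation of the tertiary C–O bonds favours this isomer, in which C8 stays equatorial, over the one with the two chains exchanged.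

Step 9
Reactants: 22 tricyclic bis-δ-lactone of the p-menthane-1,8-diol core; 23 N-methylisatoic anhydride
Product: 27 trans-3,5-bis(4-hydroxy-1-methyl-2-oxoquinolin-3-yl)-p-menthane-1,8-diol, via dilithium dienolate 24 (not isolated), via bis(lithium carbamate) adduct 25 (not isolated), via bis(aminobenzoyl) bis-lactone 26 (not isolated)
Conditions: LiN(SiMe3)2 (4.6 equiv), THF, −78 °C; 23 (2.4 equiv), −78 → 0 °C; AcOH, 25 °C; then PhMe, 100 °C
Reagents that add atoms: N-methylisatoic anhydride (23), CN1C(=O)OC(=O)c2ccccc21
Why: Double crossed-Claisen acylation followed by decarboxylation and intramolecular lactone aminolysis, the known route from ester and lactone enolates and isatoic anhydrides to 4-hydroxy-2-quinolones: each lithium enolate α-carbon of 24 (future q3) attacks the benzoyl carbonyl of 23 (future q4), the oxazinedione opens to the N-aryl carbamate 25, and the second equivalent of base per lactone stores the acidic β-keto lactone as its enolate, so that product does not quench unreacted enolate. Acetic acid protonates the carbamates, which lose CO2 to give the two N-methylanilines of 26. On warming, each nitrogen adds to its lactone carbonyl (future q2) in a 6-exo-trig closure and the tetrahedral intermediate expels the tertiary alkoxide, so that each pyridone ring closes while lactone A opens to the C8 carbinol and lactone B to the C1 carbinol, with aromatisation to the 4-hydroxy-2-quinolone as driving force. Two rings and four skeletal bonds (two q3–q4, two N–q2) are formed and no stereocentre is created: the acylated α-carbons become sp2, and C1, C3, C4 and C5 carry no acidic hydrogen, so their configuration is retained. The step needs C- rather than O-acylation at both sites and attack at the benzoyl rather than the carbamate carbonyl of 23; lithium enolates in THF acylate at carbon, the carbamate carbonyl is deactivated by nitrogen, and the N-methyl group removes the N–H that would otherwise consume base.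

Step 10
Reactants: 27 trans-3,5-bis(4-hydroxy-1-methyl-2-oxoquinolin-3-yl)-p-menthane-1,8-diol
Product: 29 CNP0229685.7, via ring B ether carbinol 28 (not isolated)
Conditions: CF3CO2H, CH2Cl2, 25 °C
Reagents that add atoms: none
Why: SN1 cycloetherification of tertiary carbinols by the q4 hydroxyl of a 4-hydroxy-2-quinolone: CF3CO2H ionises C1 and C8, the axial C5 quinolone can reach the C1 cation only from the face it occupies, which resets C1 with oxygen cis to C5 (bridged ring B), the equatorial C3 quinolone closes the trans-fused pyran ring A on C8, and because the closures are reversible the q4 oxygen rather than the q2 amide oxygen ends in each ether, the N-methyl-2-quinolone being the more stable framework.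

**Compound list**

1 | (S)-(−)-limonene | CC1=CC[C@H](CC1)C(C)=C | starting material
2 | bromohydrin: 6-bromo-p-menth-8-en-1-ol in the labels used here, OH cis and Br trans to isopropenyl (not isolated) | C[C@@]1(O)CC[C@@H](C[C@H]1Br)C(C)=C | intermediate
3 | (1R,2S,4S)-limonene 1,2-oxide, oxirane oxygen cis to isopropenyl | C[C@@]12CC[C@@H](C[C@@H]1O2)C(C)=C | intermediate
4 | hydroxy selenide: C1–OH cis, C6–SePh trans to isopropenyl (not isolated) | C[C@@]1(O)CC[C@@H](C[C@H]1[Se]c1ccccc1)C(C)=C | intermediate
5 | selenoxide of 4 (not isolated) | C[C@@]1(O)CC[C@@H](C[C@H]1[Se](=O)c1ccccc1)C(C)=C | intermediate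
6 | (1R,4S)-p-mentha-2,8-dien-1-ol, OH cis to isopropenyl (alkene C5=C6 in the labels used here) | C[C@@]1(O)CC[C@@H](C=C1)C(C)=C | intermediate
7 | triethyl orthoacetate | CCOC(C)(OCC)OCC | starting material
8 | mixed orthoester of 6 (not isolated) | CCOC(C)(OCC)O[C@]1(C)CC[C@@H](C=C1)C(C)=C | intermediate
9 | ketene acetal of 6 (not isolated) | C=C(OCC)O[C@]1(C)CC[C@@H](C=C1)C(C)=C | intermediate
10 | ethyl 2-[3-methyl-6-(prop-1-en-2-yl)cyclohex-2-en-1-yl]acetate, acetate chain on C5 cis to isopropenyl, alkene C1=C6 | CCOC(=O)C[C@@H]1C=C(C)CC[C@@H]1C(C)=C | intermediate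
11 | ethyl 2-[3-methyl-4-oxo-6-(prop-1-en-2-yl)cyclohex-2-en-1-yl]acetate, C2 ketone conjugated with C1=C6, chain cis to isopropenyl | CCOC(=O)C[C@@H]1C=C(C)C(=O)C[C@@H]1C(C)=C | intermediate
12 | ethyl bromoacetate | CCOC(=O)CBr | starting material
13 | cross-conjugated lithium enolate of 11 (not isolated) | [Li+].CCOC(=O)C[C@@H]1C=C(C)C([O-])=C[C@@H]1C(C)=C | intermediate
14 | diethyl 2,2'-[5-methyl-6-oxo-2-(prop-1-en-2-yl)cyclohex-4-ene-1,3-diyl]diacetate, C3 chain trans and C5 chain cis to isopropenyl | CCOC(=O)C[C@@H]1C=C(C)C(=O)[C@@H](CC(=O)OCC)[C@@H]1C(C)=C | intermediate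
15 | p-toluenesulfonyl hydrazide | Cc1ccc(cc1)S(=O)(=O)NN | starting material
16 | tosylhydrazone of 14 | CCOC(=O)C[C@@H]1C=C(C)C(=NNS(=O)(=O)c2ccc(C)cc2)[C@@H](CC(=O)OCC)[C@@H]1C(C)=C | intermediate
17 | N-boryl tosylhydrazide from hydride addition to 16 (not isolated) | CCOC(=O)C[C@@H]1C=C(C)C(N(B2Oc3ccccc3O2)NS(=O)(=O)c2ccc(C)cc2)[C@@H](CC(=O)OCC)[C@@H]1C(C)=C | intermediate
18 | allylic diazene (not isolated) | CCOC(=O)C[C@@H]1C=C(C)C(N=N)[C@@H](CC(=O)OCC)[C@@H]1C(C)=C | intermediate
19 | diethyl 2,2'-[5-methyl-2-(prop-1-en-2-yl)cyclohex-4-ene-1,3-diyl]diacetate, alkene C1=C2, C3 chain trans and C5 chain cis to isopropenyl | CCOC(=O)C[C@@H]1CC(C)=C[C@@H](CC(=O)OCC)[C@@H]1C(C)=C | intermediate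
20 | diacid of 19 (not isolated) | OC(=O)C[C@@H]1CC(C)=C[C@@H](CC(O)=O)[C@@H]1C(C)=C | intermediate
21 | lactone B acid: bridged δ-lactone C5–CH2–C(=O)–O–C1 with free C3 acetic acid and isopropenyl (not isolated) | CC(=C)[C@H]1[C@H](CC(O)=O)C[C@]2(C)C[C@H]1CC(=O)O2 | intermediate
22 | tricyclic bis-δ-lactone: lactone A trans-fused (C3–CH2–C(=O)–O–C8), lactone B bridged (C5–CH2–C(=O)–O–C1) | O=C1OC(C)(C)[C@H]2[C@H](C1)C[C@]1(C)C[C@H]2CC(=O)O1 | intermediate
23 | N-methylisatoic anhydride | CN1C(=O)OC(=O)c2ccccc21 | starting material
24 | dilithium dienolate of 22 (not isolated) | [Li+].[Li+].[O-]C1OC(C)(C)[C@H]2[C@H](C=1)C[C@]1(C)C[C@H]2C=C([O-])O1 | intermediate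
25 | bis(lithium carbamate) C-acylation adduct, drawn in its keto form (not isolated) | [Li+].[Li+].O=C1OC(C)(C)[C@H]2[C@H](C1C(=O)c1ccccc1N(C)C([O-])=O)C[C@]1(C)C[C@H]2C(C(=O)c2ccccc2N(C)C([O-])=O)C(=O)O1 | intermediate
26 | bis[2-(methylamino)benzoyl] bis-lactone, α-carbons unassigned (not isolated) | O=C1OC(C)(C)[C@H]2[C@H](C1C(=O)c1ccccc1NC)C[C@]1(C)C[C@H]2C(C(=O)c2ccccc2NC)C(=O)O1 | intermediate
27 | trans-3,5-bis(4-hydroxy-1-methyl-2-oxoquinolin-3-yl)-p-menthane-1,8-diol | CC(C)(O)[C@H]1[C@H](c2c(O)c3ccccc3n(C)c2=O)C[C@@](C)(O)C[C@H]1c1c(O)c2ccccc2n(C)c1=O | intermediate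
28 | ring B ether carbinol: C1–O–q4 ether closed, C8–OH and q4–OH of quinolone A free (not isolated) | CC(C)(O)[C@H]1[C@H](c2c(O)c3ccccc3n(C)c2=O)C[C@]2(C)C[C@H]1c1c(c3ccccc3n(C)c1=O)O2 | intermediate
29 | CNP0229685.7 | Cn1c(=O)c2c(c3ccccc31)OC(C)(C)[C@H]1[C@H]2C[C@]2(C)C[C@H]1c1c(c3ccccc3n(C)c1=O)O2 | target

**Step count and risks**

Total steps: 10. Longest linear sequence: 10 steps, from 1 to 29; 7, 12, 15 and 23 are bought.

Steps most likely to fail:

1. Step 4, allylic oxidation. The allyl radical may be oxygenated at the wrong terminus (C6 instead of C2), or hydrogen may be abstracted at the tertiary allylic C–H bonds, which would give regio-scrambled or over-oxidised material. The fallback sets out from 10 and avoids a free allyl radical. Catalytic SeO2 with t-BuOOH in CH2Cl2 hydroxylates by an ene reaction and [2,3]-sigmatropic shift at the ring CH2 on the more substituted alkene terminus, which should give the allylic alcohol ethyl 2-[4-hydroxy-3-methyl-6-(prop-1-en-2-yl)cyclohex-2-en-1-yl]acetate F1 with the alkene back at C1=C6. Dess–Martin oxidation of F1 returns to the route at 11.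

2. Step 9, double heteroannulation. The second acylation may stall through proton transfer between product and unreacted enolate, acylation may occur at oxygen, or the hindered N-methylaniline may fail to open the tertiary lactone. The fallback sets out from 22 and makes the N–q2 bond before the N–aryl bond. LiN(SiMe3)2 and 2-fluorobenzoyl chloride (ordinary crossed-Claisen acylation) should give the bis(2-fluorobenzoyl) bis-lactone F2. Methylamine in THF then opens both activated lactones to the bis(β-keto N-methylamide) diol F3. K2CO3 in DMF at 100 °C closes each pyridone by intramolecular SNAr of the amide nitrogen on the fluoroarene activated by the ortho-acyl group, and the route is rejoined at 27.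

3. Step 8, acid lactonisation. The C8 cation may undergo a 1,2-hydride shift from C4, or lose the C4 proton and be reprotonated, before it is trapped; either would erase the C4 configuration and divert the chains into γ-lactones. The fallback sets out from diacid 20 and uses iodonium ions instead of free cations. I2, NaHCO3, MeCN/H2O at 0 °C should give the bis-iodolactone F4 (lactone B with iodine on C2 trans to the ring oxygen, lactone A with a CH2I group on C8). Bu3SnH, AIBN, benzene, 80 °C then removes both iodine atoms and returns to the route at 22.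

**Further compounds**

F1 | step 4 | ethyl 2-[4-hydroxy-3-methyl-6-(prop-1-en-2-yl)cyclohex-2-en-1-yl]acetate, carbinol centre unassigned | CCOC(=O)C[C@@H]1C=C(C)C(O)C[C@@H]1C(C)=C
F2 | step 9 | bis(2-fluorobenzoyl) bis-lactone, α-carbons unassigned | O=C1OC(C)(C)[C@H]2[C@H](C1C(=O)c1ccccc1F)C[C@]1(C)C[C@H]2C(C(=O)c2ccccc2F)C(=O)O1
F3 | step 9 | bis(β-keto N-methylamide) of the p-menthane-1,8-diol core, α-carbons unassigned | CC(C)(O)[C@H]1[C@H](C(C(=O)NC)C(=O)c2ccccc2F)C[C@@](C)(O)C[C@H]1C(C(=O)NC)C(=O)c1ccccc1F
F4 | step 8 | bis-iodolactone: C2 iodide trans to the lactone B oxygen, CH2I on C8 (C8 unassigned) | O=C1OC(C)(CI)[C@H]2[C@H](C1)[C@H](I)[C@]1(C)C[C@H]2CC(=O)O1
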